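Ring B has carbon at C1' (the bond to C2) and oxygen at C3' and C5', the exact pattern of a 5-substituted cyclohexane-1,3-dione. Everything therefore rests on cutting C1'–C6' and C4'–C5', which leaves a but-3-en-2-one side chain on C2 plus dimethyl malonate. One operation, conjugate addition followed by Claisen ring closure, assembles all six ring B carbons at the correct oxidation level. Enol ether formation and dehydrogenation later give phenol and methyl ether without selective methylation. The precursor is the (2S)-5,7-bis(MOM)-8-prenylchroman carrying the (E)-enone at C2. Its stereocentre comes from a Sharpless epoxidation with 6-exo phenol opening. Its enone comes from a Wittig reaction, because metathesis would also engage the prenyl alkene.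

Key step: step 9

Abbreviations: prenyl = 3-methylbut-2-en-1-yl; MOM = methoxymethyl; chroman = 3,4-dihydro-2H-chromene.

Assumption: in step 2 the second MOM group is taken up by the unhindered ortho hydroxyl (O-6), so that O-2 stays free; this regiochemistry is to be confirmed at 4 before going on.

Remark: 18–20 are drawn as keto tautomers. Undefined centres are epimer mixtures that converge at 20 or 24. From 12 to 25 the priority order at C2 is O1 > exocyclic carbon > C3 > H, so the descriptor stays (S).

Step 1
Reactants: 1 2,4,6-trihydroxybenzaldehyde; 2 prenyl bromide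
Product: 3 2,4,6-trihydroxy-3-prenylbenzaldehyde
Conditions: KOH (2 equiv), H2O, 0 °C; 2 (0.9 equiv), 0 °C → rt; cold 1 M HCl to pH 4
Reagents that add atoms: none
Why: C-alkylation of an ambident phloroglucinolate anion (SN2 with a soft allylic bromide): in water the phenolate oxygens are hydrogen-bond solvated, so bond formation should occur at the ring carbon, C3 and C5 are equivalent so only one mono-C-prenyl product exists, and a deficit of 2 limits double alkylation.

Step 2
Reactants: 3 2,4,6-trihydroxy-3-prenylbenzaldehyde
Product: 4 2-hydroxy-4,6-bis(methoxymethoxy)-3-prenylbenzaldehyde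
Conditions: MOMCl (2.2 equiv), iPr2NEt (3 equiv), CH2Cl2, 0 °C → rt
Reagents that add atoms: chloromethyl methyl ether, COCCl
Why: Selective Williamson-type O-alkylation: the unchelated 4-OH and the less hindered of the two ortho hydroxyls (6-OH) should react, after which the last hydroxyl is locked in a hydrogen bond to the formyl oxygen and shielded by the prenyl group, so exactly the oxygen that becomes O1 stays free.

Step 3
Reactants: 4 2-hydroxy-4,6-bis(methoxymethoxy)-3-prenylbenzaldehyde; 5 (triphenylphosphoranylidene)acetaldehyde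
Product: 6 (2E)-3-[2-hydroxy-4,6-bis(methoxymethoxy)-3-prenylphenyl]prop-2-enal
Conditions: 5 (1.2 equiv), toluene, 80 °C
Reagents that add atoms: none
Why: Wittig olefination with a stabilised formylmethylene ylide, the standard (E)-selective access to 2-hydroxycinnamaldehydes, which needs no added base and therefore tolerates the free phenol, the acetals and the prenyl group.

Step 4
Reactants: 6 (2E)-3-[2-hydroxy-4,6-bis(methoxymethoxy)-3-prenylphenyl]prop-2-enal
Product: 7 5,7-bis(methoxymethoxy)-8-prenylchroman-2-ol (lactol, anomer mixture)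
Conditions: Hantzsch ester (diethyl 2,6-dimethyl-1,4-dihydropyridine-3,5-dicarboxylate, 1.2 equiv), Bn2NH·CF3CO2H (10 mol %), THF, rt → 40 °C
Reagents that add atoms: none
Why: Organocatalytic transfer hydrogenation via an iminium ion: only the C=C conjugated to the iminium accepts hydride from the Hantzsch ester, so the prenyl alkene is untouched where catalytic hydrogenation would not discriminate, and the saturated aldehyde is trapped by the neighbouring phenol as lactol 7.

Step 5
Reactants: 7 5,7-bis(methoxymethoxy)-8-prenylchroman-2-ol; 8 methyl (triphenylphosphoranylidene)acetate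
Product: 9 methyl (2E)-5-[2-hydroxy-4,6-bis(methoxymethoxy)-3-prenylphenyl]pent-2-enoate
Conditions: 8 (1.3 equiv), toluene, 40 °C
Reagents that add atoms: none
Why: Wittig olefination of a lactol through its open hydroxy aldehyde tautomer with a stabilised ylide, (E)-selective and neutral enough that the liberated hindered phenol should not add to the new enoate.

Step 6
Reactants: 9 methyl (2E)-5-[2-hydroxy-4,6-bis(methoxymethoxy)-3-prenylphenyl]pent-2-enoate
Product: 10 (2E)-5-[2-hydroxy-4,6-bis(methoxymethoxy)-3-prenylphenyl]pent-2-en-1-ol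
Conditions: iBu2AlH (3.5 equiv), CH2Cl2, −78 → −20 °C; aq. potassium sodium tartrate
Reagents that add atoms: none
Why: 1,2-Reduction of an α,β-unsaturated ester with iBu2AlH to the (E)-allylic alcohol, in which the first equivalent is consumed by the phenol and the acetals and the isolated alkene are inert at low temperature.

Step 7
Reactants: 10 (2E)-5-[2-hydroxy-4,6-bis(methoxymethoxy)-3-prenylphenyl]pent-2-en-1-ol
Product: 12 (1R)-1-[(2S)-5,7-bis(methoxymethoxy)-8-prenylchroman-2-yl]ethane-1,2-diol, via epoxy alcohol 11 (not isolated)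
Conditions: Ti(OiPr)4 (1.1 equiv), D-(−)-diethyl tartrate (1.3 equiv), tBuOOH (1.5 equiv, decane), 4 Å MS, CH2Cl2, −20 °C; then 0 °C → rt; 10% aq. tartaric acid
Reagents that add atoms: tert-butyl hydroperoxide, CC(C)(C)OO
Why: Sharpless asymmetric epoxidation followed in the same flask by titanium-assisted intramolecular epoxide opening: only the alkene of the titanium-bound allylic alcohol is oxidised (the prenyl alkene has no directing hydroxyl), D-(−)-diethyl tartrate directs oxygen to the face that gives the (2R,3R)-epoxide 11, and the phenol attacks C3 of the epoxy alcohol in a 6-exo-tet SN2 opening with inversion, which sets C2 as (S) and leaves an (R)-carbinol that is sacrificed in step 8.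

Step 8
Reactants: 12 (1R)-1-[(2S)-5,7-bis(methoxymethoxy)-8-prenylchroman-2-yl]ethane-1,2-diol; 13 1-(triphenylphosphoranylidene)propan-2-one
Product: 15 (3E)-4-[(2S)-5,7-bis(methoxymethoxy)-8-prenylchroman-2-yl]but-3-en-2-one, via chroman-2-carbaldehyde 14 (not isolated)
Conditions: NaIO4 on SiO2, CH2Cl2, rt, filter; filtrate + 13 (1.8 equiv), rt
Reagents that add atoms: none
Why: Malaprade glycol cleavage followed by Wittig olefination with a stabilised acetylmethylene ylide: the α-aryloxy aldehyde is never concentrated or exposed to a base stronger than the ylide, so C2 should keep its configuration, the alkene is formed (E), and no metathesis catalyst that could engage the prenyl alkene is needed.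

Step 9
Reactants: 15 (3E)-4-[(2S)-5,7-bis(methoxymethoxy)-8-prenylchroman-2-yl]but-3-en-2-one; 16 dimethyl malonate
Product: 18 methyl 2-[(2S)-5,7-bis(methoxymethoxy)-8-prenylchroman-2-yl]-4,6-dioxocyclohexane-1-carboxylate (epimer mixture at the two new ring carbons), via Michael adduct 17 (not isolated)
Conditions: 16 (1.5 equiv), NaOMe (1.2 equiv), MeOH, 0 °C; add 15, 0 °C → rt; then reflux; AcOH to pH 5 at 0 °C
Reagents that add atoms: none
Why: Sodium dimethyl malonate, pre-formed with the malonate in excess so that the enone never meets free methoxide, adds 1,4 to C1' (bond C1'–C6') to give keto diester 17; on heating, the reversibly formed enolate of the terminal methyl group (C4') attacks one malonate ester carbonyl (C5'), methoxide leaves, and the tricarbonyl product is deprotonated at once, which makes the sequence irreversible. The closest known reaction type is the classical Michael–Claisen (Dieckmann-type) annulation of enones with malonates that gives dimedone and other 5-substituted cyclohexane-1,3-diones. Ring B closes in a 6-(enolendo)-exo-trig mode, and since the internal C2' enolate could only form a four-membered ring, the regiochemistry of closure is dictated by ring size. The new centres C1' and C6' need no control: C1' forms under substrate bias from C2 as a mixture, C6' equilibrates through the enol to the trans arrangement, and both are erased (C6' in step 10, C1' in steps 10 to 12). The selectivity that matters is conjugate addition versus γ-deprotonation at C2–H, and it is secured by the low basicity of the malonate anion relative to the dienolate, by the unhindered (E)-disubstituted acceptor and by running the addition at 0 °C before any heating. Once C1' is sp3 the C2–H is no longer vinylogously acidic, so the hot methoxide of the closure phase cannot touch the stereocentre.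

Step 10
Reactants: 18 methyl 2-[(2S)-5,7-bis(methoxymethoxy)-8-prenylchroman-2-yl]-4,6-dioxocyclohexane-1-carboxylate
Product: 20 5-[(2S)-5,7-bis(methoxymethoxy)-8-prenylchroman-2-yl]cyclohexane-1,3-dione, via keto acid 19 (not isolated)
Conditions: 2 M aq. NaOH, MeOH, 70 °C; cool, AcOH to pH 4.5; 60 °C
Reagents that add atoms: water (as hydroxide), O (its oxygen enters 19 only and leaves again as CO2)
Why: Ester saponification followed by decarboxylation of the β-keto acid through the usual cyclic six-membered transition state: hot alkali is harmless to the enolate-protected dione, the MOM ethers and the prenyl group, the acetate-buffered pH spares the acetals, and because 20 is symmetric about C1' the epimer mixture collapses to one compound.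

Step 11
Reactants: 20 5-[(2S)-5,7-bis(methoxymethoxy)-8-prenylchroman-2-yl]cyclohexane-1,3-dione
Product: 21 3-methoxy-5-[(2S)-5,7-bis(methoxymethoxy)-8-prenylchroman-2-yl]cyclohex-2-en-1-one (two epimers at ring carbon 5)
Conditions: Me3SiCHN2 (1.3 equiv, Et2O), toluene–MeOH 4:1, 0 °C → rt
Reagents that add atoms: (trimethylsilyl)diazomethane, C[Si](C)(C)C=[N+]=[N-]
Why: O-Methylation of a vinylogous acid by a diazomethane equivalent under neutral conditions, chosen over acid-catalysed enol etherification in methanol that would strip the MOM groups; the two carbonyls are diastereotopic, so two C1' epimers should form, and these converge in step 12.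

Step 12
Reactants: 21 3-methoxy-5-[(2S)-5,7-bis(methoxymethoxy)-8-prenylchroman-2-yl]cyclohex-2-en-1-one
Product: 24 3-[(2S)-5,7-bis(methoxymethoxy)-8-prenylchroman-2-yl]-5-methoxyphenol, via sulfilimine adduct 22 (not isolated), via cross-conjugated dienone 23 (not isolated)
Conditions: LiN(iPr)2 (1.15 equiv), THF, −78 °C; PhS(Cl)=NtBu (1.3 equiv), −78 °C → rt; aq. NH4Cl
Reagents that add atoms: N-tert-butylbenzenesulfinimidoyl chloride, CC(C)(C)N=S(Cl)c1ccccc1 (its atoms enter 22 only and leave again in the elimination)
Why: Mukaiyama dehydrogenation of a lithium enolate: LiN(iPr)2 deprotonates the vinylogous ester kinetically at the α' carbon (the regiochemistry of the Stork–Danheiser alkylation), the enolate attacks sulfur anti to the chromanyl group so that the sulfilimine nitrogen lies syn to H–C1' and removes it in a five-membered syn elimination, and dienone 23 tautomerises to the phenol, all without an oxidant that could touch the prenyl alkene or ring A.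

Step 13
Reactants: 24 3-[(2S)-5,7-bis(methoxymethoxy)-8-prenylchroman-2-yl]-5-methoxyphenol
Product: 25 (2S)-2-(3-hydroxy-5-methoxyphenyl)-8-prenylchroman-5,7-diol (CNP0173255.1)
Conditions: HCl (ca. 0.5 M, from conc. aq. HCl) in MeOH, rt → 40 °C; NaHCO3
Reagents that add atoms: none
Why: Acid-catalysed acetal exchange (MOM cleavage) with methanol as acceptor, the standard last step for prenylated polyphenols: acetal ionisation is much faster than the protonation of the trisubstituted alkene that would start cyclisation onto the 7-OH, and C2–O1 should not ionise because both ring B oxygens are meta to C1'.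

Compound list

1 | 2,4,6-trihydroxybenzaldehyde | O=Cc1c(O)cc(O)cc1O | starting material
2 | prenyl bromide (1-bromo-3-methylbut-2-ene) | CC(C)=CCBr | starting material
3 | 2,4,6-trihydroxy-3-prenylbenzaldehyde | O=Cc1c(O)cc(O)c(CC=C(C)C)c1O | intermediate
4 | 2-hydroxy-4,6-bis(methoxymethoxy)-3-prenylbenzaldehyde | O=Cc1c(OCOC)cc(OCOC)c(CC=C(C)C)c1O | intermediate
5 | (triphenylphosphoranylidene)acetaldehyde | O=CC=P(c1ccccc1)(c1ccccc1)c1ccccc1 | starting material
6 | (2E)-3-[2-hydroxy-4,6-bis(methoxymethoxy)-3-prenylphenyl]prop-2-enal | O=C/C=C/c1c(OCOC)cc(OCOC)c(CC=C(C)C)c1O | intermediate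
7 | 5,7-bis(methoxymethoxy)-8-prenylchroman-2-ol (anomer mixture) | OC1CCc2c(OCOC)cc(OCOC)c(CC=C(C)C)c2O1 | intermediate
8 | methyl (triphenylphosphoranylidene)acetate | COC(=O)C=P(c1ccccc1)(c1ccccc1)c1ccccc1 | starting material
9 | methyl (2E)-5-[2-hydroxy-4,6-bis(methoxymethoxy)-3-prenylphenyl]pent-2-enoate | COC(=O)/C=C/CCc1c(OCOC)cc(OCOC)c(CC=C(C)C)c1O | intermediate
10 | (2E)-5-[2-hydroxy-4,6-bis(methoxymethoxy)-3-prenylphenyl]pent-2-en-1-ol | OC/C=C/CCc1c(OCOC)cc(OCOC)c(CC=C(C)C)c1O | intermediate
11 | [(2R,3R)-3-{2-[2-hydroxy-4,6-bis(methoxymethoxy)-3-prenylphenyl]ethyl}oxiran-2-yl]methanol | OC[C@H]1O[C@@H]1CCc2c(OCOC)cc(OCOC)c(CC=C(C)C)c2O | intermediate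
12 | (1R)-1-[(2S)-5,7-bis(methoxymethoxy)-8-prenylchroman-2-yl]ethane-1,2-diol | OC[C@@H](O)[C@@H]1CCc2c(OCOC)cc(OCOC)c(CC=C(C)C)c2O1 | intermediate
13 | 1-(triphenylphosphoranylidene)propan-2-one | CC(=O)C=P(c1ccccc1)(c1ccccc1)c1ccccc1 | starting material
14 | (2S)-5,7-bis(methoxymethoxy)-8-prenylchroman-2-carbaldehyde | O=C[C@@H]1CCc2c(OCOC)cc(OCOC)c(CC=C(C)C)c2O1 | intermediate
15 | (3E)-4-[(2S)-5,7-bis(methoxymethoxy)-8-prenylchroman-2-yl]but-3-en-2-one | CC(=O)/C=C/[C@@H]1CCc2c(OCOC)cc(OCOC)c(CC=C(C)C)c2O1 | intermediate
16 | dimethyl malonate | COC(=O)CC(=O)OC | starting material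
17 | dimethyl 2-{1-[(2S)-5,7-bis(methoxymethoxy)-8-prenylchroman-2-yl]-3-oxobutyl}propanedioate (epimers at C1') | CC(=O)CC(C(C(=O)OC)C(=O)OC)[C@@H]1CCc2c(OCOC)cc(OCOC)c(CC=C(C)C)c2O1 | intermediate
18 | methyl 2-[(2S)-5,7-bis(methoxymethoxy)-8-prenylchroman-2-yl]-4,6-dioxocyclohexane-1-carboxylate (epimer mixture) | COC(=O)C1C(=O)CC(=O)CC1[C@@H]3CCc2c(OCOC)cc(OCOC)c(CC=C(C)C)c2O3 | intermediate
19 | 2-[(2S)-5,7-bis(methoxymethoxy)-8-prenylchroman-2-yl]-4,6-dioxocyclohexane-1-carboxylic acid | OC(=O)C1C(=O)CC(=O)CC1[C@@H]3CCc2c(OCOC)cc(OCOC)c(CC=C(C)C)c2O3 | intermediate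
20 | 5-[(2S)-5,7-bis(methoxymethoxy)-8-prenylchroman-2-yl]cyclohexane-1,3-dione | O=C1CC(=O)CC(C1)[C@@H]3CCc2c(OCOC)cc(OCOC)c(CC=C(C)C)c2O3 | intermediate
21 | 3-methoxy-5-[(2S)-5,7-bis(methoxymethoxy)-8-prenylchroman-2-yl]cyclohex-2-en-1-one (two epimers) | COC1=CC(=O)CC(C1)[C@@H]3CCc2c(OCOC)cc(OCOC)c(CC=C(C)C)c2O3 | intermediate
22 | 6-(N-tert-butyl-S-phenylsulfinimidoyl)-3-methoxy-5-[(2S)-5,7-bis(methoxymethoxy)-8-prenylchroman-2-yl]cyclohex-2-en-1-one | COC1=CC(=O)C(S(=NC(C)(C)C)c4ccccc4)C(C1)[C@@H]3CCc2c(OCOC)cc(OCOC)c(CC=C(C)C)c2O3 | intermediate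
23 | 3-methoxy-5-[(2S)-5,7-bis(methoxymethoxy)-8-prenylchroman-2-yl]cyclohexa-2,5-dien-1-one | COC1=CC(=O)C=C(C1)[C@@H]3CCc2c(OCOC)cc(OCOC)c(CC=C(C)C)c2O3 | intermediate
24 | 3-[(2S)-5,7-bis(methoxymethoxy)-8-prenylchroman-2-yl]-5-methoxyphenol | COc1cc(O)cc([C@@H]2CCc3c(OCOC)cc(OCOC)c(CC=C(C)C)c3O2)c1 | intermediate
25 | (2S)-2-(3-hydroxy-5-methoxyphenyl)-8-prenylchroman-5,7-diol | COc1cc(O)cc([C@@H]2CCc3c(O)cc(O)c(CC=C(C)C)c3O2)c1 | target

Total step count: 13. Longest linear sequence: 13 steps (1 → 25); 2, 5, 8, 13 and 16 are purchased.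

Steps most likely to fail

1. Step 9 (key step).
- What may go wrong: γ-deprotonation of enone 15 competes with conjugate addition. The configuration at C2 then erodes and the double bond drifts into conjugation with O1. The Claisen closure may also stall at the open adduct.
- Fallback (sets out from 12, comes back at 18): the roles of donor and acceptor are exchanged. Diol 12 would be cleaved as in step 8 to aldehyde 14 and olefinated with ylide 8 to methyl (2E)-3-[(2S)-5,7-bis(methoxymethoxy)-8-prenylchroman-2-yl]prop-2-enoate F1. The γ-hydrogen of F1 is several pK units less acidic than that of the enone, and F1 has no enolisable acyl group. Methyl acetoacetate (CC(=O)CC(=O)OC) and NaOMe in MeOH would add at C1' to give dimethyl 2-acetyl-3-[(2S)-5,7-bis(methoxymethoxy)-8-prenylchroman-2-yl]pentanedioate F2. The acetyl methyl enolate of F2 would then close onto the chain ester and give the same tricarbonyl ester 18. This is the equally classical acrylate–acetoacetate form of the annulation.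

2. Step 7.
- What may go wrong: the electron-rich free phenol competes with the allylic alcohol for titanium, which erodes facial selectivity. The phenol may also be degraded oxidatively by the hydroperoxide.
- Fallback (sets out from 9, comes back at 12): epoxidation and ring closure are decoupled by masking the phenol. Enoate 9 would be silylated (tBuMe2SiOTf, 2,6-lutidine, CH2Cl2) to methyl (2E)-5-[2-(tert-butyldimethylsilyloxy)-4,6-bis(methoxymethoxy)-3-prenylphenyl]pent-2-enoate F3. F3 would be reduced with iBu2AlH to (2E)-5-[2-(tert-butyldimethylsilyloxy)-4,6-bis(methoxymethoxy)-3-prenylphenyl]pent-2-en-1-ol F4. F4 would be epoxidised under catalytic Sharpless conditions with D-(−)-diethyl tartrate to [(2R,3R)-3-{2-[2-(tert-butyldimethylsilyloxy)-4,6-bis(methoxymethoxy)-3-prenylphenyl]ethyl}oxiran-2-yl]methanol F5. Bu4NF in THF would then release the phenoxide, which closes 6-exo with inversion to diol 12.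

3. Step 12.
- What may go wrong: the emerging phenol transfers a proton to unreacted enolate, which stalls conversion. The electrophilic sulfur reagent may also attack the very electron-rich ring A.
- Fallback (sets out from 21, comes back at 24 through 23): carbon–heteroatom bond formation and elimination are separated in a selenoxide route. LiN(iPr)2 and then PhSeCl in THF at −78 °C would give 3-methoxy-6-(phenylselanyl)-5-[(2S)-5,7-bis(methoxymethoxy)-8-prenylchroman-2-yl]cyclohex-2-en-1-one F6, which can be purified. One equivalent of mCPBA in CH2Cl2 at −78 °C would oxidise selenium far faster than the prenyl alkene. This gives 3-methoxy-6-(phenylseleninyl)-5-[(2S)-5,7-bis(methoxymethoxy)-8-prenylchroman-2-yl]cyclohex-2-en-1-one F7. Warming with iPr2NH as scavenger would trigger syn elimination to 23 and tautomerisation to 24.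

Further compounds

F1 | step 9 | methyl (2E)-3-[(2S)-5,7-bis(methoxymethoxy)-8-prenylchroman-2-yl]prop-2-enoate | COC(=O)/C=C/[C@@H]1CCc2c(OCOC)cc(OCOC)c(CC=C(C)C)c2O1
F2 | step 9 | dimethyl 2-acetyl-3-[(2S)-5,7-bis(methoxymethoxy)-8-prenylchroman-2-yl]pentanedioate | COC(=O)CC(C(C(C)=O)C(=O)OC)[C@@H]1CCc2c(OCOC)cc(OCOC)c(CC=C(C)C)c2O1
F3 | step 7 | methyl (2E)-5-[2-(tert-butyldimethylsilyloxy)-4,6-bis(methoxymethoxy)-3-prenylphenyl]pent-2-enoate | COC(=O)/C=C/CCc1c(OCOC)cc(OCOC)c(CC=C(C)C)c1O[Si](C)(C)C(C)(C)C
F4 | step 7 | (2E)-5-[2-(tert-butyldimethylsilyloxy)-4,6-bis(methoxymethoxy)-3-prenylphenyl]pent-2-en-1-ol | OC/C=C/CCc1c(OCOC)cc(OCOC)c(CC=C(C)C)c1O[Si](C)(C)C(C)(C)C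
F5 | step 7 | [(2R,3R)-3-{2-[2-(tert-butyldimethylsilyloxy)-4,6-bis(methoxymethoxy)-3-prenylphenyl]ethyl}oxiran-2-yl]methanol | OC[C@H]1O[C@@H]1CCc2c(OCOC)cc(OCOC)c(CC=C(C)C)c2O[Si](C)(C)C(C)(C)C
F6 | step 12 | 3-methoxy-6-(phenylselanyl)-5-[(2S)-5,7-bis(methoxymethoxy)-8-prenylchroman-2-yl]cyclohex-2-en-1-one | COC1=CC(=O)C([Se]c4ccccc4)C(C1)[C@@H]3CCc2c(OCOC)cc(OCOC)c(CC=C(C)C)c2O3
F7 | step 12 | 3-methoxy-6-(phenylseleninyl)-5-[(2S)-5,7-bis(methoxymethoxy)-8-prenylchroman-2-yl]cyclohex-2-en-1-one | COC1=CC(=O)C([Se](=O)c4ccccc4)C(C1)[C@@H]3CCc2c(OCOC)cc(OCOC)c(CC=C(C)C)c2O3
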